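## Retrosynthetic overview

1. The target comes from diketo diacid 37 by double Wittig methylenation (C8 in the unprimed half B, C7' in the primed half A). 37 comes from bis-decalin dialdehyde 34 by hydrogenation of C1=C2 and C1'=C2', desilylation and oxidation.
2. Key disconnection: in each decalin cut C5–C10 and C3–C4 (retro-[4+2] after adding C1=C2). All four decalin rings then arise in one operation from the monocyclic bis-trienal 31.
3. Enabling feature: in both halves the carboxyl carbon C19 sits on C4, next to the ring-fusion carbon C5, and C10 carries a methyl. Ring A (C1–C5, C10) is therefore a cyclohexene retron with C4=C5 as an (E)-2-methylenal dienophile and C10(Me)=C1–C2=C3 as the diene. Ring B (C5–C10) is the four-atom tether; its oxygen (C8 in B, C7' in A) later becomes the exocyclic methylene.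
4. 31 comes from the central cyclohexene, made by an auxiliary-controlled Diels–Alder reaction of diene 11 (arm A, from a trans-alkylated γ-lactone as a temporary ring) with acrylimide 13. Arm B is grown by Johnson–Claisen rearrangement and a syn-aldol; both dienes come from Zr-catalysed carboalumination–vinylation of alkynes.
5. Ring order: γ-lactone (temporary) → central cyclohexene → rings A and B of both decalins together. The two decalins have the same relative but opposite absolute configuration, so each is steered by its own tether stereocentres.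

Key step: step 25

Remark (locants): labdane-type numbering is used for both halves, C1–C20 for half B and primed for half A. The central ring is C12'–C13'(C16')=C14'–C15'–C15–C14; C14 carries C13(C16)=C12–C11–C9.
Remark (abbreviation): Ra = –C11'H2–C9'H(C≡CH)–C8'H2–C7'H(OTBS)–C6'H2–C5'H=C4'(CH3)–C19'H2OTBS, configured as in 11.
Remark (assumptions): (−)-Ipc2B(allyl), the Ohira–Bestmann reagent and both benzyl auxiliaries are taken as purchasable. The C13 carbinol of 17 and the anomeric centre of 9 are left undefined because both are destroyed in the next step.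

## Route

Step 1
Reactants: 1 methyl 4-oxobutanoate
Product: 3 (5R)-5-allyloxolan-2-one, via hydroxy ester 2 (not isolated)
Conditions: (−)-Ipc2B(allyl), Et2O, −78 °C; NaOH, H2O2; then p-TsOH (cat.), CH2Cl2, rt
Reagents that add atoms: (−)-B-allyldiisopinocampheylborane, C=CCB([C@@H]1C[C@@H]2C[C@H]([C@H]1C)C2(C)C)[C@@H]1C[C@@H]2C[C@H]([C@H]1C)C2(C)C
Why: Brown allylation through a chair-like six-membered transition state, in which the isopinocampheyl groups from (+)-α-pinene deliver allyl to one aldehyde face and set C7' (R), followed by lactonisation of the γ-hydroxy ester.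

Step 2
Reactants: 3 (5R)-5-allyloxolan-2-one
Product: 4 lactone enoate
Conditions: methyl methacrylate (10 equiv), Grubbs second-generation catalyst (5 mol %), CH2Cl2, 40 °C
Reagents that add atoms: methyl methacrylate, C=C(C)C(=O)OC
Why: Olefin cross-metathesis of a terminal alkene with a 1,1-disubstituted acrylate should give the thermodynamically favoured (E)-trisubstituted enoate, which fixes the C5'=C4' geometry.

Step 3
Reactants: 5 (2E)-3-methylpent-2-en-4-yn-1-ol
Product: 6 (2E)-3-methylpenta-2,4-dien-1-ol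
Conditions: H2 (1 atm), Lindlar catalyst, quinoline, EtOAc/hexane, rt
Reagents that add atoms: none
Why: Lindlar semi-hydrogenation reduces the terminal alkyne to the vinyl group and leaves the (E)-trisubstituted alkene untouched.

Step 4
Reactants: 6 (2E)-3-methylpenta-2,4-dien-1-ol
Product: 7 (3E)-5-bromo-3-methylpenta-1,3-diene
Conditions: PBr3 (0.4 equiv), Et2O, −10 °C; used at once
Reagents that add atoms: phosphorus tribromide, BrP(Br)Br
Why: Conversion of the primary allylic alcohol into the bromide via its phosphite ester (SN2) should retain the alkene geometry; the 3-methylpentadienyl system is symmetric, so direct and vinylogous substitution give the same constitution.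

Step 5
Reactants: 4 lactone enoate; 7 dienyl bromide
Product: 8 trans-alkylated lactone
Conditions: LDA (1.05 equiv), THF, −78 °C; then 7, DMPU, −78 → −40 °C
Reagents that add atoms: none
Why: Kinetic lactone enolate alkylation, in which the α-CH2 of the lactone is deprotonated faster than the γ-position of the α-methyl enoate and the allylic bromide enters anti to the C7' substituent (trans-2,4 lactone), which sets C9'.

Step 6
Reactants: 8 trans-alkylated lactone
Product: 9 lactol diol (anomeric mixture)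
Conditions: DIBAL-H (3.5 equiv), CH2Cl2, −78 °C; aq. Rochelle salt
Reagents that add atoms: none
Why: DIBAL reduction stops at the lactol (aluminium hemiacetal stable at −78 °C) while the conjugated ester is reduced 1,2 to the allylic alcohol.

Step 7
Reactants: 9 lactol diol
Product: 10 (2E,5S,7S,9E)-7-ethynyl-2,10-dimethyldodeca-2,9,11-triene-1,5-diol
Conditions: Ohira–Bestmann reagent (1.5 equiv), K2CO3, MeOH, 0 °C → rt
Reagents that add atoms: dimethyl (1-diazo-2-oxopropyl)phosphonate, CC(=O)C(=[N+]=[N-])P(=O)(OC)OC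
Why: Seyferth–Gilbert homologation (Ohira–Bestmann variant) of the hydroxy aldehyde in equilibrium with the lactol gives the C10'≡C1' alkyne and frees the C7' hydroxyl under carbonate conditions that should not epimerise C9'.

Step 8
Reactants: 10 alkynyl diol
Product: 11 bis-TBS ether (arm A diene)
Conditions: TBSCl (2.5 equiv), imidazole, DMF, rt
Reagents that add atoms: tert-butyldimethylsilyl chloride, CC(C)(C)[Si](C)(C)Cl
Why: Standard silylation protects both hydroxyls against the Lewis acids and organometallics that follow.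

Step 9
Reactants: 12 (4R)-4-benzyl-1,3-oxazolidin-2-one
Product: 13 (4R)-3-acryloyl-4-benzyl-1,3-oxazolidin-2-one
Conditions: acryloyl chloride, Et3N, LiCl, THF, 0 °C → rt
Reagents that add atoms: acryloyl chloride, C=CC(Cl)=O
Why: N-Acylation under mild amine/LiCl activation avoids the anionic polymerisation seen with lithiated oxazolidinones.

Step 10
Reactants: 11 arm A diene; 13 acrylimide (2 equiv)
Product: 14 cis-cyclohexene imide
Conditions: Et2AlCl (1.4 equiv per 13), CH2Cl2, −78 °C
Reagents that add atoms: none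
Why: Lewis-acid-promoted Diels–Alder reaction of the chiral N-acryloyloxazolidinone, in which the cationic bidentate aluminium chelate holds the s-cis acrylimide, the benzyl group blocks the Cα-Si face so the (E)-diene adds endo to the Cα-Re face (C14 S, C12' cis to it), and the dienophile β-carbon bonds to the unsubstituted diene terminus C15'.

Step 11
Reactants: 14 cis-cyclohexene imide
Product: 15 Weinreb amide
Conditions: MeNHOMe·HCl (3 equiv), Me3Al (3 equiv), CH2Cl2, 0 °C → rt
Reagents that add atoms: N,O-dimethylhydroxylamine hydrochloride, CNOC.Cl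
Why: Aluminium-amide transamination at the exocyclic carbonyl gives the Weinreb amide and releases auxiliary 12 without a base strong enough to epimerise C14.

Step 12
Reactants: 15 Weinreb amide
Product: 16 methyl ketone
Conditions: MeMgBr (2.2 equiv), THF, −20 → 0 °C
Reagents that add atoms: methylmagnesium bromide, C[Mg]Br
Why: Weinreb ketone synthesis, in which the chelated tetrahedral intermediate survives until work-up so that one methyl (C16) adds and the cis C14 centre is not enolised.

Step 13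
Reactants: 16 methyl ketone
Product: 17 tertiary allylic alcohol (C13 epimers)
Conditions: CH2=CHMgBr (3 equiv), anhydrous CeCl3 (3 equiv), THF, −78 °C
Reagents that add atoms: vinylmagnesium bromide, C=C[Mg]Br
Why: 1,2-Addition of the vinylcerium reagent suppresses enolisation of the ketone; the new C13 carbinol centre is destroyed in the next step.

Step 14
Reactants: 17 tertiary allylic alcohol
Product: 18 ethyl (E)-γ,δ-unsaturated ester
Conditions: MeC(OEt)3 (10 equiv), EtCO2H (0.1 equiv), xylene, 140 °C, EtOH distilled off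
Reagents that add atoms: triethyl orthoacetate, CC(OCC)(OCC)OCC
Why: Johnson–Claisen rearrangement through a chair in which the bulky ring substituent on C13 sits pseudo-equatorial should give mainly the (E)-C12=C13 alkene and delivers C11, C9 and the C10 ester in one step.

Step 15
Reactants: 18 ethyl ester
Product: 19 carboxylic acid
Conditions: LiOH·H2O (5 equiv), THF/MeOH/H2O, rt; then 1 M HCl to pH 3
Reagents that add atoms: lithium hydroxide, [Li+].[OH-]
Why: Saponification of the unhindered ethyl ester; silyl ethers and the alkyne are stable to aqueous LiOH at rt.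

Step 16
Reactants: 19 carboxylic acid; 20 (4R)-4-benzyl-1,3-thiazolidine-2-thione
Product: 21 N-acylthiazolidinethione
Conditions: DCC (1.2 equiv), DMAP (0.1 equiv), CH2Cl2, 0 °C → rt
Reagents that add atoms: none
Why: Carbodiimide N-acylation installs the auxiliary that controls the aldol step and can later be reduced directly to the aldehyde.

Step 17
Reactants: 22 pent-4-enal
Product: 23 methyl (2E)-2-methyl-6-oxohex-2-enoate
Conditions: methyl methacrylate (10 equiv), Grubbs second-generation catalyst (5 mol %), CH2Cl2, 40 °C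
Reagents that add atoms: methyl methacrylate, C=C(C)C(=O)OC
Why: Olefin cross-metathesis as in step 2; the aldehyde is tolerated and the (E)-enoate should form.

Step 18
Reactants: 21 N-acylthiazolidinethione; 23 aldehyde (1.3 equiv)
Product: 24 syn-aldol adduct
Conditions: TiCl4 (1.05 equiv), i-Pr2NEt (1.1 equiv), NMP (1.0 equiv), CH2Cl2, 0 °C; then 23, −78 → 0 °C
Reagents that add atoms: none
Why: Titanium-enolate syn-aldol of the N-acylthiazolidinethione, in which the chlorotitanium (Z)-enolate reacts through a non-chelated Zimmerman–Traxler chair on the face away from the benzyl group and sets C9 (R) and C8 (S) with C11 and the C8 oxygen syn along C7–C10, i.e. both equatorial in the later ring-B chair.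

Step 19
Reactants: 24 syn-aldol adduct
Product: 25 C8 silyl ether
Conditions: TBSOTf (1.5 equiv), 2,6-lutidine (2.5 equiv), CH2Cl2, −78 → 0 °C
Reagents that add atoms: tert-butyldimethylsilyl triflate, CC(C)(C)[Si](C)(C)OS(=O)(=O)C(F)(F)F
Why: Silylation of the hindered secondary alcohol with the silyl triflate blocks retro-aldol and gives the bulky equatorial group wanted in the key step.

Step 20
Reactants: 25 C8 silyl ether
Product: 26 C10 aldehyde with free C19 allylic alcohol
Conditions: DIBAL-H (4.5 equiv), CH2Cl2, −78 °C, 1 h; MeOH, aq. Rochelle salt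
Reagents that add atoms: none
Why: DIBAL reduces the N-acylthiazolidinethione to a hemithioaminal aluminate that holds the aldehyde oxidation level until work-up, while the conjugated ester is reduced 1,2 to the allylic alcohol.

Step 21
Reactants: 26 aldehyde
Product: 27 bis-alkyne
Conditions: Ohira–Bestmann reagent (1.5 equiv), K2CO3, MeOH, 0 °C → rt
Reagents that add atoms: dimethyl (1-diazo-2-oxopropyl)phosphonate, CC(=O)C(=[N+]=[N-])P(=O)(OC)OC
Why: Ohira–Bestmann homologation of the α-branched aldehyde gives the C10≡C1 alkyne under carbonate conditions that should not epimerise C9.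

Step 22
Reactants: 27 bis-alkyne
Product: 28 bis-alkyne diol
Conditions: HF·pyridine, pyridine, THF, 0 °C
Reagents that add atoms: none
Why: Buffered HF·pyridine cleaves the primary allylic TBS ether (C19') much faster than the two hindered secondary ones.

Step 23
Reactants: 28 bis-alkyne diol
Product: 30 bis-dienyl diol, via bis-alkenylalane 29 (not isolated)
Conditions: Me3Al (8 equiv), Cp2ZrCl2 (0.5 equiv), H2O (2 equiv), CH2Cl2, −20 °C; then CH2=CHBr (6 equiv), ZnCl2, Pd(PPh3)4 (10 mol %), THF, rt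
Reagents that add atoms: trimethylaluminium, C[Al](C)C; vinyl bromide, C=CBr
Why: Zirconium-catalysed syn-carboalumination (Negishi) places methyl (C20, C20') on the internal alkyne carbon cis to aluminium, and Pd/Zn-mediated coupling with vinyl bromide proceeds with retention, so both dienes should form with the tether "outside" and the methyl "inside".

Step 24
Reactants: 30 bis-dienyl diol
Product: 31 bis-trienal
Conditions: MnO2 (40 equiv), CH2Cl2, rt
Reagents that add atoms: none
Why: MnO2 oxidises only the allylic primary alcohols, without E/Z isomerisation, to the two (E)-2-methylenals.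

Step 25
Reactants: 31 bis-trienal
Product: 34 bis-decalin dialdehyde, via B-ring mono-adduct 32 (not isolated), via A-ring mono-adduct 33 (not isolated)
Conditions: Me2AlCl (3.0 equiv), CH2Cl2 (0.005 M), −78 → −20 °C
Reagents that add atoms: none
Why: Me2AlCl binds each aldehyde and lowers the LUMO of the (E)-2-methylenal, so each arm undergoes a concerted, asynchronous intramolecular [4+2] cycloaddition that forms C3–C4 and C5–C10 (C3'–C4' and C5'–C10'). The closest known reaction is the Lewis-acid-promoted type-1 intramolecular Diels–Alder reaction of (2E,8E)-2-methylundeca-2,8,10-trienals, which gives trans-fused octalins with an aldehyde on a quaternary carbon. In each half ring A closes as the new cyclohexene through the carbonyl-endo transition state, and ring B closes as the four-atom tether (C6–C9 or C6'–C9') in a chair. C4 is fixed by the (E)-enal geometry (CHO cis to H5, methyl cis to C20), the trans fusion at C5/C10 by the endo mode with the (E)-diene whose methyl is "inside", and the absolute face by the tether stereocentres, since C9–CH2R with C8–OTBS (arm B) and C9'–CH2R with C7'–OTBS (arm A) are all equatorial in only one chair. The step needs endo over exo and one π-face per arm, which aluminium complexation and the matched trans-1,2 (arm B) and cis-1,3 (arm A) tether substituents should secure; each enal reaches only its own diene through a six-membered tether, so crossed cycloadditions are not expected at high dilution. Mono-adducts 32 and 33 react on under the same conditions.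

Step 26
Reactants: 34 bis-decalin dialdehyde
Product: 35 tetrahydro dialdehyde
Conditions: H2 (1 atm), RhCl(PPh3)3 (10 mol %), benzene, rt
Reagents that add atoms: none
Why: Homogeneous hydrogenation with Wilkinson's catalyst should be selective for the two cis-disubstituted ring alkenes over the trisubstituted C12=C13 and C13'=C14' alkenes; the α-quaternary aldehydes should not be decarbonylated at rt.

Step 27
Reactants: 35 tetrahydro dialdehyde
Product: 36 diol dialdehyde
Conditions: TBAF (6 equiv), THF, 40 °C; aq. NH4Cl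
Reagents that add atoms: none
Why: Fluoride cleaves both secondary silyl ethers; the aldehydes carry no α-hydrogen and tolerate the basic fluoride.

Step 28
Reactants: 36 diol dialdehyde
Product: 37 diketo diacid
Conditions: Jones reagent (CrO3, H2SO4, H2O), acetone, 0 °C
Reagents that add atoms: water, O
Why: Jones oxidation converts both secondary alcohols into ketones and both hindered aldehydes (via their hydrates) into carboxylic acids; isolated trisubstituted alkenes should tolerate brief exposure at 0 °C.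

Step 29
Reactants: 37 diketo diacid
Product: 38 CNP0240573.1 (target)
Conditions: Ph3PCH3Br (10 equiv), KOtBu (9.5 equiv), THF, 65 °C; then aq. NaH2PO4
Reagents that add atoms: methyltriphenylphosphonium bromide, C[P+](c1ccccc1)(c1ccccc1)c1ccccc1.[Br-]
Why: Double Wittig methylenation with excess ylide (the acids travel as carboxylates) installs C17 and C17'; any epimerisation at C9 under the basic conditions converges on the equatorial side chain, which is the target configuration.

## Compound list

1 | methyl 4-oxobutanoate | COC(=O)CCC=O | starting material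
2 | methyl (4R)-4-hydroxyhept-6-enoate | COC(=O)CC[C@@H](O)CC=C | intermediate
3 | (5R)-5-allyloxolan-2-one | O=C1O[C@@H](CC=C)CC1 | intermediate
4 | methyl (2E)-2-methyl-4-[(2R)-5-oxooxolan-2-yl]but-2-enoate | O=C1O[C@@H](C/C=C(\C)C(=O)OC)CC1 | intermediate
5 | (2E)-3-methylpent-2-en-4-yn-1-ol | OC/C=C(\C)C#C | starting material
6 | (2E)-3-methylpenta-2,4-dien-1-ol | OC/C=C(\C)C=C | intermediate
7 | (3E)-5-bromo-3-methylpenta-1,3-diene | BrC/C=C(\C)C=C | intermediate
8 | methyl (2E)-2-methyl-4-{(2S,4S)-4-[(2E)-3-methylpenta-2,4-dienyl]-5-oxooxolan-2-yl}but-2-enoate (trans-2,4 lactone; ring C2 = C7', C4 = C9') | O=C1O[C@@H](C/C=C(\C)C(=O)OC)C[C@@H]1C/C=C(\C)C=C | intermediate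
9 | (2E)-4-{(2S,4S)-5-hydroxy-4-[(2E)-3-methylpenta-2,4-dienyl]oxolan-2-yl}-2-methylbut-2-en-1-ol (lactol, anomers) | OC1O[C@@H](C/C=C(\C)CO)C[C@@H]1C/C=C(\C)C=C | intermediate
10 | (2E,5S,7S,9E)-7-ethynyl-2,10-dimethyldodeca-2,9,11-triene-1,5-diol | OC/C(C)=C/C[C@H](O)C[C@H](C/C=C(\C)C=C)C#C | intermediate
11 | 1,5-bis-TBS ether of 10 (arm A diene) | CC(C)(C)[Si](C)(C)OC/C(C)=C/C[C@H](O[Si](C)(C)C(C)(C)C)C[C@H](C/C=C(\C)C=C)C#C | intermediate
12 | (4R)-4-benzyl-1,3-oxazolidin-2-one | O=C1N[C@H](Cc2ccccc2)CO1 | starting material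
13 | (4R)-3-acryloyl-4-benzyl-1,3-oxazolidin-2-one | C=CC(=O)N1[C@H](Cc2ccccc2)COC1=O | intermediate
14 | (4R)-4-benzyl-3-{[(1S,6S)-5-methyl-6-Ra-cyclohex-4-en-1-yl]carbonyl}oxazolidin-2-one (cis; ring C1 = C14, C6 = C12') | CC(C)(C)[Si](C)(C)OC/C(C)=C/C[C@H](O[Si](C)(C)C(C)(C)C)C[C@H](C[C@@H]1C(C)=CCC[C@@H]1C(=O)N1[C@H](Cc2ccccc2)COC1=O)C#C | intermediate
15 | (1S,6S)-N-methoxy-N,5-dimethyl-6-Ra-cyclohex-4-ene-1-carboxamide | CC(C)(C)[Si](C)(C)OC/C(C)=C/C[C@H](O[Si](C)(C)C(C)(C)C)C[C@H](C[C@@H]1C(C)=CCC[C@@H]1C(=O)N(C)OC)C#C | intermediate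
16 | 1-[(1S,6S)-5-methyl-6-Ra-cyclohex-4-en-1-yl]ethanone | CC(C)(C)[Si](C)(C)OC/C(C)=C/C[C@H](O[Si](C)(C)C(C)(C)C)C[C@H](C[C@@H]1C(C)=CCC[C@@H]1C(C)=O)C#C | intermediate
17 | 2-[(1S,6S)-5-methyl-6-Ra-cyclohex-4-en-1-yl]but-3-en-2-ol (C13 epimers) | CC(C)(C)[Si](C)(C)OC/C(C)=C/C[C@H](O[Si](C)(C)C(C)(C)C)C[C@H](C[C@@H]1C(C)=CCC[C@@H]1C(C)(O)C=C)C#C | intermediate
18 | ethyl (4E)-5-[(1S,6S)-5-methyl-6-Ra-cyclohex-4-en-1-yl]hex-4-enoate | CC(C)(C)[Si](C)(C)OC/C(C)=C/C[C@H](O[Si](C)(C)C(C)(C)C)C[C@H](C[C@@H]1C(C)=CCC[C@@H]1/C(C)=C/CCC(=O)OCC)C#C | intermediate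
19 | (4E)-5-[(1S,6S)-5-methyl-6-Ra-cyclohex-4-en-1-yl]hex-4-enoic acid | CC(C)(C)[Si](C)(C)OC/C(C)=C/C[C@H](O[Si](C)(C)C(C)(C)C)C[C@H](C[C@@H]1C(C)=CCC[C@@H]1/C(C)=C/CCC(=O)O)C#C | intermediate
20 | (4R)-4-benzyl-1,3-thiazolidine-2-thione | S=C1N[C@H](Cc2ccccc2)CS1 | starting material
21 | N-acyl-(4R)-4-benzylthiazolidine-2-thione of acid 19 | CC(C)(C)[Si](C)(C)OC/C(C)=C/C[C@H](O[Si](C)(C)C(C)(C)C)C[C@H](C[C@@H]1C(C)=CCC[C@@H]1/C(C)=C/CCC(=O)N1[C@H](Cc2ccccc2)CSC1=S)C#C | intermediate
22 | pent-4-enal | C=CCCC=O | starting material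
23 | methyl (2E)-2-methyl-6-oxohex-2-enoate | O=CCC/C=C(\C)C(=O)OC | intermediate
24 | syn-aldol adduct: thioimide carbonyl C10, C9 (R) bearing the C11 chain, C8 (S) carbinol, chain C7–C6–C5=C4(C18)–C19O2Me (E) | CC(C)(C)[Si](C)(C)OC/C(C)=C/C[C@H](O[Si](C)(C)C(C)(C)C)C[C@H](C[C@@H]1C(C)=CCC[C@@H]1/C(C)=C/C[C@@H](C(=O)N1[C@H](Cc2ccccc2)CSC1=S)[C@@H](O)CC/C=C(\C)C(=O)OC)C#C | intermediate
25 | C8 O-TBS ether of 24 | CC(C)(C)[Si](C)(C)OC/C(C)=C/C[C@H](O[Si](C)(C)C(C)(C)C)C[C@H](C[C@@H]1C(C)=CCC[C@@H]1/C(C)=C/C[C@@H](C(=O)N1[C@H](Cc2ccccc2)CSC1=S)[C@@H](O[Si](C)(C)C(C)(C)C)CC/C=C(\C)C(=O)OC)C#C | intermediate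
26 | C10 aldehyde with C8 OTBS and free (E)-allylic C19 alcohol | CC(C)(C)[Si](C)(C)OC/C(C)=C/C[C@H](O[Si](C)(C)C(C)(C)C)C[C@H](C[C@@H]1C(C)=CCC[C@@H]1/C(C)=C/C[C@@H](C=O)[C@@H](O[Si](C)(C)C(C)(C)C)CC/C=C(\C)CO)C#C | intermediate
27 | bis-alkyne (C10≡C1 and C10'≡C1'), C19 OH free, C19' OTBS, C8 and C7' OTBS | CC(C)(C)[Si](C)(C)OC/C(C)=C/C[C@H](O[Si](C)(C)C(C)(C)C)C[C@H](C[C@@H]1C(C)=CCC[C@@H]1/C(C)=C/C[C@@H](C#C)[C@@H](O[Si](C)(C)C(C)(C)C)CC/C=C(\C)CO)C#C | intermediate
28 | bis-alkyne diol (C19 and C19' OH free; C8 and C7' OTBS) | OC/C(C)=C/C[C@H](O[Si](C)(C)C(C)(C)C)C[C@H](C[C@@H]1C(C)=CCC[C@@H]1/C(C)=C/C[C@@H](C#C)[C@@H](O[Si](C)(C)C(C)(C)C)CC/C=C(\C)CO)C#C | intermediate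
29 | bis(alkenyl-dimethylalane) of 28 (Me on C10 and C10', AlMe2 on C1 and C1', both hydroxyls as O–AlMe2) | C[Al](C)OC/C(C)=C/C[C@H](O[Si](C)(C)C(C)(C)C)C[C@H](C[C@@H]1C(C)=CCC[C@@H]1/C(C)=C/C[C@@H](/C(C)=C/[Al](C)C)[C@@H](O[Si](C)(C)C(C)(C)C)CC/C=C(\C)CO[Al](C)C)/C(C)=C/[Al](C)C | intermediate
30 | bis-dienyl diol: (E)-C10(C20)=C1–C2=C3 and (E)-C10'(C20')=C1'–C2'=C3' dienes, C19 and C19' allylic alcohols | OC/C(C)=C/C[C@H](O[Si](C)(C)C(C)(C)C)C[C@H](C[C@@H]1C(C)=CCC[C@@H]1/C(C)=C/C[C@@H](/C(C)=C/C=C)[C@@H](O[Si](C)(C)C(C)(C)C)CC/C=C(\C)CO)/C(C)=C/C=C | intermediate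
31 | bis-trienal: 30 with both C19 and C19' as (E)-2-methylenal aldehydes | O=C/C(C)=C/C[C@H](O[Si](C)(C)C(C)(C)C)C[C@H](C[C@@H]1C(C)=CCC[C@@H]1/C(C)=C/C[C@@H](/C(C)=C/C=C)[C@@H](O[Si](C)(C)C(C)(C)C)CC/C=C(\C)C=O)/C(C)=C/C=C | intermediate
32 | mono-adduct with half B cyclised (trans-decalin, C1=C2, C19 CHO), arm A still a trienal | O=C/C(C)=C/C[C@H](O[Si](C)(C)C(C)(C)C)C[C@H](C[C@@H]1C(C)=CCC[C@@H]1/C(C)=C/C[C@@H]1[C@@H](O[Si](C)(C)C(C)(C)C)CC[C@H]2[C@@]1(C)C=CC[C@]2(C)C=O)/C(C)=C/C=C | intermediate
33 | mono-adduct with half A cyclised (trans-decalin, C1'=C2', C19' CHO), arm B still a trienal | CC(C)(C)[Si](C)(C)O[C@@H]1C[C@H](C[C@@H]2C(C)=CCC[C@@H]2/C(C)=C/C[C@@H](/C(C)=C/C=C)[C@@H](O[Si](C)(C)C(C)(C)C)CC/C=C(\C)C=O)[C@@]2(C)C=CC[C@@](C)(C=O)[C@@H]2C1 | intermediate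
34 | bis-decalin dialdehyde: both trans-decalins with C1=C2 and C1'=C2', equatorial C19 and C19' CHO, equatorial C8 and C7' OTBS | CC(C)(C)[Si](C)(C)O[C@@H]1C[C@H](C[C@@H]2C(C)=CCC[C@@H]2/C(C)=C/C[C@@H]2[C@@H](O[Si](C)(C)C(C)(C)C)CC[C@H]3[C@@]2(C)C=CC[C@]3(C)C=O)[C@@]2(C)C=CC[C@@](C)(C=O)[C@@H]2C1 | intermediate
35 | tetrahydro dialdehyde (rings A and A' saturated) | CC(C)(C)[Si](C)(C)O[C@@H]1C[C@H](C[C@@H]2C(C)=CCC[C@@H]2/C(C)=C/C[C@@H]2[C@@H](O[Si](C)(C)C(C)(C)C)CC[C@H]3[C@@]2(C)CCC[C@]3(C)C=O)[C@@]2(C)CCC[C@@](C)(C=O)[C@@H]2C1 | intermediate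
36 | C8,C7'-diol C19,C19'-dialdehyde | O[C@@H]1C[C@H](C[C@@H]2C(C)=CCC[C@@H]2/C(C)=C/C[C@@H]2[C@@H](O)CC[C@H]3[C@@]2(C)CCC[C@]3(C)C=O)[C@@]2(C)CCC[C@@](C)(C=O)[C@@H]2C1 | intermediate
37 | 8,7'-diketo 19,19'-diacid | O=C1C[C@H](C[C@@H]2C(C)=CCC[C@@H]2/C(C)=C/C[C@@H]2C(=O)CC[C@H]3[C@@]2(C)CCC[C@]3(C)C(=O)O)[C@@]2(C)CCC[C@@](C)(C(=O)O)[C@@H]2C1 | intermediate
38 | CNP0240573.1 | C=C1C[C@H](C[C@@H]2C(C)=CCC[C@@H]2/C(C)=C/C[C@@H]2C(=C)CC[C@H]3[C@@]2(C)CCC[C@]3(C)C(=O)O)[C@@]2(C)CCC[C@@](C)(C(=O)O)[C@@H]2C1 | target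

## Summary

Total step count: 29.
Longest linear sequence: 25 steps (1, 2, 5–8, 10–16, 18–29); steps 3, 4, 9 and 17 are side branches.

Steps most likely to fail:

Step 25. The "inside" methyl on C10 and C10' disfavours the s-cis diene, so the cycloadditions may be slow enough for Lewis-acid-induced diene isomerisation or loss of endo and facial control to compete. The fallback sets out from 31 and returns at 34. The enals are converted with 1,2-bis(trimethylsilyloxy)ethane and catalytic TMSOTf (CH2Cl2, −78 °C) into the bis(1,3-dioxolane) F1. Catalytic TfOH at −78 → −40 °C then ionises each acetal to a 2-alkoxyallyl cation, a far stronger dienophile, and the ionic Diels–Alder reaction should give the bis-dioxolane adduct F2 with the same endo sense. PPTS in wet acetone returns dialdehyde 34.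

Step 10. The 1-alkyl and 2-methyl groups of the diene direct in opposite senses, so part of the material may add with the reversed regiochemistry, and complexation of the silyl ethers by the stoichiometric aluminium reagent may erode facial control. The fallback sets out from 11 and returns at 15. A catalytic enantioselective Diels–Alder reaction of 11 with 3-acryloyloxazolidin-2-one under 10 mol % of the square-planar Cu(II)–(S,S)-tert-butyl-bis(oxazoline) hexafluoroantimonate complex (CH2Cl2, −20 °C) should give the cis-adduct F3; here the facial control comes from the ligand and the dienophile is a more strongly polarised cationic chelate. Me3Al/MeNHOMe·HCl then converts it into Weinreb amide 15.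

Step 20. The aldehyde may be released from the aluminium hemithioaminal before the ester is consumed and then be reduced on to the primary alcohol. The fallback sets out from 25 and returns at 27. LiBH4/MeOH (Et2O, 0 °C) reduces only the thioimide to the primary alcohol F4, Dess–Martin periodinane gives the aldehyde F5, and the Ohira–Bestmann reagent gives the alkyne F6. Only then does DIBAL-H (2.2 equiv, −78 °C) reduce the enoate to the allylic alcohol 27.

Further compounds
F1 | step 25 | bis(1,3-dioxolane) of bis-trienal 31 | O1CCOC1/C(C)=C/C[C@H](O[Si](C)(C)C(C)(C)C)C[C@H](C[C@@H]2C(C)=CCC[C@@H]2/C(C)=C/C[C@@H](/C(C)=C/C=C)[C@@H](O[Si](C)(C)C(C)(C)C)CC/C=C(\C)C2OCCO2)/C(C)=C/C=C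
F2 | step 25 | bis(1,3-dioxolane) of bis-decalin dialdehyde 34 | CC(C)(C)[Si](C)(C)O[C@@H]1C[C@H](C[C@@H]2C(C)=CCC[C@@H]2/C(C)=C/C[C@@H]2[C@@H](O[Si](C)(C)C(C)(C)C)CC[C@H]3[C@@]2(C)C=CC[C@]3(C)C2OCCO2)[C@@]2(C)C=CC[C@@](C)(C3OCCO3)[C@@H]2C1
F3 | step 10 | 3-{[(1S,6S)-5-methyl-6-Ra-cyclohex-4-en-1-yl]carbonyl}oxazolidin-2-one | CC(C)(C)[Si](C)(C)OC/C(C)=C/C[C@H](O[Si](C)(C)C(C)(C)C)C[C@H](C[C@@H]1C(C)=CCC[C@@H]1C(=O)N1CCOC1=O)C#C
F4 | step 20 | C10 primary alcohol with C8 OTBS and intact methyl enoate | CC(C)(C)[Si](C)(C)OC/C(C)=C/C[C@H](O[Si](C)(C)C(C)(C)C)C[C@H](C[C@@H]1C(C)=CCC[C@@H]1/C(C)=C/C[C@@H](CO)[C@@H](O[Si](C)(C)C(C)(C)C)CC/C=C(\C)C(=O)OC)C#C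
F5 | step 20 | C10 aldehyde with C8 OTBS and intact methyl enoate | CC(C)(C)[Si](C)(C)OC/C(C)=C/C[C@H](O[Si](C)(C)C(C)(C)C)C[C@H](C[C@@H]1C(C)=CCC[C@@H]1/C(C)=C/C[C@@H](C=O)[C@@H](O[Si](C)(C)C(C)(C)C)CC/C=C(\C)C(=O)OC)C#C
F6 | step 20 | bis-alkyne with C8 OTBS and intact methyl enoate | CC(C)(C)[Si](C)(C)OC/C(C)=C/C[C@H](O[Si](C)(C)C(C)(C)C)C[C@H](C[C@@H]1C(C)=CCC[C@@H]1/C(C)=C/C[C@@H](C#C)[C@@H](O[Si](C)(C)C(C)(C)C)CC/C=C(\C)C(=O)OC)C#C
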